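**Plan**

1. Numbering: C1 (alkyne CH) to C15 (CH3); O1 bridges C6/C9 (oxolane), O2 bridges C7/C12 (oxepane). The enabling feature is the all-cis oxolane O1–C6–C7–C8–C9 with O2 on C7: C7–O2 is the Baeyer–Villiger product of a C7 acetyl group, and an all-cis 3-acetyl oxolane is what a Prins–pinacol rearrangement of a 4-methyl-4-vinyl-1,3-dioxolane delivers.
2. Cuts, in retrosynthetic order: C3=C4 (Peterson enyne olefination); O2–C12 together with C13–Br (bromoetherification of a 12E-alkene); C10–Br (from C10–O with inversion); C7–O2 (from C7–acetyl); C8–C9 and C6–C7 together (Prins–pinacol); the two acetal C9–O bonds; then carbinol–C7 (vinyl Grignard) and C10–C11 (glycolate alkylation).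
3. Forward: diol 8 (C4–C8, from L-malic acid) and aldehyde 18 (C9–C15) are joined as acetal 19; step 13 closes the oxolane, step 18 closes the oxepane, and C1–C3 is added last.
4. Stereochemistry: C6 comes from L-malic acid; C10 from an auxiliary-controlled alkylation (R), inverted to S on bromination; C9 and C7 are relayed from C6 through the chair Prins–pinacol transition state; C12/C13 come from anti addition to the E-alkene during the bicyclic closure; the 3Z alkene comes from the Peterson elimination.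

Key step: step 13

Remark: diol 8 and acetal 19 are carried as mixtures at the tertiary carbinol and acetal carbons, because both centres are erased in step 13.

**Route**

Step 1
Reactants: 1 L-malic acid
Product: 2 2-[(4S)-2,2-dimethyl-5-oxo-1,3-dioxolan-4-yl]acetic acid
Conditions: 2,2-dimethoxypropane, p-TsOH (cat.), rt
Reagents that add atoms: 2,2-dimethoxypropane, COC(C)(C)OC
Why: Acid-catalysed acetonide formation engages the α-hydroxy acid as the five-membered dioxolanone in preference to the six-membered alternative, leaving the C4 carboxyl free and the stereocentre untouched.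

Step 2
Reactants: 2 2-[(4S)-2,2-dimethyl-5-oxo-1,3-dioxolan-4-yl]acetic acid
Product: 3 (5S)-5-(2-hydroxyethyl)-2,2-dimethyl-1,3-dioxolan-4-one
Conditions: BH3·THF, THF, 0 °C to rt
Reagents that add atoms: none
Why: Chemoselective borane reduction: the free carboxylic acid is reduced much faster than the lactone-type dioxolanone carbonyl.

Step 3
Reactants: 3 (5S)-5-(2-hydroxyethyl)-2,2-dimethyl-1,3-dioxolan-4-one
Product: 4 (5S)-5-[2-(tert-butyldiphenylsilyloxy)ethyl]-2,2-dimethyl-1,3-dioxolan-4-one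
Conditions: t-BuPh2SiCl, imidazole, CH2Cl2, 0 °C to rt
Reagents that add atoms: tert-butyl(chloro)diphenylsilane, CC(C)(C)[Si](Cl)(c1ccccc1)c1ccccc1
Why: Imidazole-promoted silyl ether formation caps the primary alcohol before it can lactonise onto the dioxolanone.

Step 4
Reactants: 4 (5S)-5-[2-(tert-butyldiphenylsilyloxy)ethyl]-2,2-dimethyl-1,3-dioxolan-4-one
Product: 5 (2S)-4-(tert-butyldiphenylsilyloxy)-2-hydroxy-N-methoxy-N-methylbutanamide
Conditions: MeNH(OMe)·HCl, AlMe3, CH2Cl2, 0 °C to rt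
Reagents that add atoms: N,O-dimethylhydroxylamine hydrochloride, CNOC.Cl
Why: Weinreb aminolysis: the aluminium amide opens the activated dioxolanone acyl group with loss of acetone, giving the α-hydroxy Weinreb amide without touching C6.

Step 5
Reactants: 5 (2S)-4-(tert-butyldiphenylsilyloxy)-2-hydroxy-N-methoxy-N-methylbutanamide
Product: 6 (3S)-5-(tert-butyldiphenylsilyloxy)-3-hydroxypentan-2-one
Conditions: MeMgBr (3 equiv), THF, −20 to 0 °C
Reagents that add atoms: methylmagnesium bromide, C[Mg]Br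
Why: Grignard addition to a Weinreb amide stops at the ketone because the chelated tetrahedral magnesium adduct survives until work-up; one equivalent is consumed by the free hydroxyl.

Step 6
Reactants: 6 (3S)-5-(tert-butyldiphenylsilyloxy)-3-hydroxypentan-2-one; 7 vinylmagnesium bromide
Product: 8 (4S)-6-(tert-butyldiphenylsilyloxy)-3-methylhex-1-ene-3,4-diol (both C3 epimers)
Conditions: 7 (3 equiv), THF, −78 to 0 °C
Reagents that add atoms: none
Why: Grignard 1,2-addition to the magnesium alkoxide of the α-hydroxy ketone gives the tertiary allylic alcohol; the new carbinol centre needs no control because it becomes the acetyl carbonyl in step 13.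

Step 7
Reactants: 9 (4S)-4-benzyl-1,3-oxazolidin-2-one; 10 benzyloxyacetyl chloride
Product: 12 (4S)-4-benzyl-3-[2-(benzyloxy)acetyl]-1,3-oxazolidin-2-one, via N-lithio oxazolidinone 11 (not isolated)
Conditions: n-BuLi, THF, −78 °C; then 10, −78 to 0 °C
Reagents that add atoms: none
Why: N-Acylation of the lithiated Evans oxazolidinone with an acid chloride.

Step 8
Reactants: 13 (E)-1-bromopent-2-ene
Product: 14 (E)-1-iodopent-2-ene
Conditions: NaI, acetone, rt, dark
Reagents that add atoms: sodium iodide, [Na+].[I-]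
Why: Finkelstein exchange (SN2 at the primary allylic carbon, driven by precipitation of NaBr) gives the more reactive iodide needed for low-temperature glycolate alkylation, with the E geometry retained.

Step 9
Reactants: 12 (4S)-4-benzyl-3-[2-(benzyloxy)acetyl]-1,3-oxazolidin-2-one; 14 (E)-1-iodopent-2-ene
Product: 16 (4S)-4-benzyl-3-[(2R,4E)-2-(benzyloxy)hept-4-enoyl]-1,3-oxazolidin-2-one, via sodium enolate 15 (not isolated)
Conditions: NaN(SiMe3)2, THF, −78 °C; then 14 (3 equiv), −78 to −45 °C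
Reagents that add atoms: none
Why: Evans-type asymmetric alkylation of a glycolate imide: the chelated (Z)-sodium enolate is alkylated on the face opposite the benzyl group of the auxiliary, which sets C10 as R.

Step 10
Reactants: 16 (4S)-4-benzyl-3-[(2R,4E)-2-(benzyloxy)hept-4-enoyl]-1,3-oxazolidin-2-one
Product: 17 (2R,4E)-2-(benzyloxy)hept-4-en-1-ol
Conditions: LiBH4, MeOH (1 equiv), Et2O, 0 °C
Reagents that add atoms: none
Why: Reductive cleavage of the N-acyl oxazolidinone by hydride attack at the exocyclic carbonyl releases the primary alcohol and the auxiliary without affecting C10 or the alkene.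

Step 11
Reactants: 17 (2R,4E)-2-(benzyloxy)hept-4-en-1-ol
Product: 18 (2R,4E)-2-(benzyloxy)hept-4-enal
Conditions: Dess–Martin periodinane, NaHCO3, CH2Cl2, 0 °C to rt
Reagents that add atoms: none
Why: Dess–Martin oxidation under buffered, non-basic conditions should give the α-benzyloxy aldehyde without epimerising C10; it is used at once.

Step 12
Reactants: 8 (4S)-6-(tert-butyldiphenylsilyloxy)-3-methylhex-1-ene-3,4-diol; 18 (2R,4E)-2-(benzyloxy)hept-4-enal
Product: 19 (5S)-2-[(1R,3E)-1-(benzyloxy)hex-3-en-1-yl]-5-[2-(tert-butyldiphenylsilyloxy)ethyl]-4-ethenyl-4-methyl-1,3-dioxolane (mixture at C2 and C4)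
Conditions: p-TsOH·H2O (cat.), MgSO4, CH2Cl2, 0 °C to rt
Reagents that add atoms: none
Why: Acid-catalysed acetalisation of the 1,2-diol with the aldehyde under dehydrating conditions forms the 1,3-dioxolane; mild acid and short contact should keep C10 intact.

Step 13
Reactants: 19 (5S)-2-[(1R,3E)-1-(benzyloxy)hex-3-en-1-yl]-5-[2-(tert-butyldiphenylsilyloxy)ethyl]-4-ethenyl-4-methyl-1,3-dioxolane
Product: 22 1-[(2S,3S,5S)-5-[(1R,3E)-1-(benzyloxy)hex-3-en-1-yl]-2-[2-(tert-butyldiphenylsilyloxy)ethyl]oxolan-3-yl]ethan-1-one, via oxocarbenium ion 20 (not isolated), via oxan-4-yl cation 21 (not isolated)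
Conditions: SnCl4 (2 equiv), CH2Cl2, −78 to −20 °C; cold aq. NaHCO3 quench
Reagents that add atoms: none
Why: SnCl4 ionises the acetal at the tertiary allylic oxygen to the (E)-oxocarbenium ion on O1 (20); the vinyl terminus C8 attacks C9 in a 6-endo Prins cyclisation through a chair with the C5 and C10 arms equatorial (21), and the ring bond from the carbinol carbon to C6 then migrates to C7, contracting the oxane to the oxolane and turning the carbinol carbon into the acetyl carbonyl. This is the known Prins–pinacol rearrangement of 4-alkenyl-1,3-dioxolanes to 3-acyl tetrahydrofurans, here applied to an α-benzyloxy aldehyde acetal. The oxolane therefore arises by 6-endo-trig closure followed by a 1,2-shift ring contraction, not by a direct five-membered closure. C9 is set by the chair (E-oxocarbenium ion, both arms equatorial, relayed from C6), and C7 by suprafacial migration of C6 onto the cation face turned toward it, so the acetyl group, the C5 arm and the C10 arm should end up all-cis. The step needs ionisation toward O1 (the other oxocarbenium ion cannot reach the alkene in a six-membered array and can only reclose), retention at C6 and C10 (C6 migrates with retention; low temperature disfavours an oxonia-Cope/aldol detour and α-epimerisation), and a kinetic quench before the cis ketone equilibrates.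

Step 14
Reactants: 22 1-[(2S,3S,5S)-5-[(1R,3E)-1-(benzyloxy)hex-3-en-1-yl]-2-[2-(tert-butyldiphenylsilyloxy)ethyl]oxolan-3-yl]ethan-1-one
Product: 23 (2S,3S,5S)-5-[(1R,3E)-1-(benzyloxy)hex-3-en-1-yl]-2-[2-(tert-butyldiphenylsilyloxy)ethyl]oxolan-3-yl acetate
Conditions: Me3SiOOSiMe3 (3 equiv), SnCl4 (1 equiv), 4 Å molecular sieves, CH2Cl2, −20 to 0 °C
Reagents that add atoms: bis(trimethylsilyl) peroxide, C[Si](C)(C)OO[Si](C)(C)C
Why: Lewis-acid-promoted Baeyer–Villiger oxidation with a silyl peroxide: the secondary carbon C7 migrates in preference to methyl with retention, and because this peroxide adds to the activated carbonyl but does not epoxidise isolated alkenes, the 12E-alkene should survive.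

Step 15
Reactants: 23 (2S,3S,5S)-5-[(1R,3E)-1-(benzyloxy)hex-3-en-1-yl]-2-[2-(tert-butyldiphenylsilyloxy)ethyl]oxolan-3-yl acetate
Product: 24 (2S,3S,5S)-2-[2-(tert-butyldiphenylsilyloxy)ethyl]-5-[(1R,3E)-1-hydroxyhex-3-en-1-yl]oxolan-3-yl acetate
Conditions: BCl3·SMe2, CH2Cl2, 0 °C to rt
Reagents that add atoms: none
Why: Lewis-acid debenzylation cleaves the benzyl ether by benzylic C–O scission while tolerating the alkene, the acetate and the silyl ether, which hydrogenolysis would not.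

Step 16
Reactants: 24 (2S,3S,5S)-2-[2-(tert-butyldiphenylsilyloxy)ethyl]-5-[(1R,3E)-1-hydroxyhex-3-en-1-yl]oxolan-3-yl acetate
Product: 25 (2S,3S,5S)-5-[(1S,3E)-1-bromohex-3-en-1-yl]-2-[2-(tert-butyldiphenylsilyloxy)ethyl]oxolan-3-yl acetate
Conditions: CBr4, P(n-C8H17)3, toluene, 70 °C
Reagents that add atoms: tetrabromomethane, BrC(Br)(Br)Br
Why: Appel-type bromination: bromide displaces the alkoxyphosphonium ion at C10 in an SN2 reaction, inverting the R carbinol to the S bromide of the target.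

Step 17
Reactants: 25 (2S,3S,5S)-5-[(1S,3E)-1-bromohex-3-en-1-yl]-2-[2-(tert-butyldiphenylsilyloxy)ethyl]oxolan-3-yl acetate
Product: 26 (2S,3S,5S)-5-[(1S,3E)-1-bromohex-3-en-1-yl]-2-[2-(tert-butyldiphenylsilyloxy)ethyl]oxolan-3-ol
Conditions: i-Bu2AlH, CH2Cl2, −78 °C
Reagents that add atoms: none
Why: Reductive ester cleavage at low temperature frees the C7 hydroxyl without producing a free alkoxide that could displace the cis-disposed C10 bromide.

Step 18
Reactants: 26 (2S,3S,5S)-5-[(1S,3E)-1-bromohex-3-en-1-yl]-2-[2-(tert-butyldiphenylsilyloxy)ethyl]oxolan-3-ol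
Product: 27 tert-butyl{2-[(1S,3R,5S,6S,8S)-5-bromo-3-[(1S)-1-bromopropyl]-2,7-dioxabicyclo[4.2.1]nonan-8-yl]ethoxy}diphenylsilane
Conditions: 2,4,4,6-tetrabromocyclohexa-2,5-dien-1-one, CH2Cl2, −78 to 0 °C
Reagents that add atoms: 2,4,4,6-tetrabromocyclohexa-2,5-dien-1-one, O=C1C(Br)=CC(Br)(Br)C=C1Br
Why: Bromoetherification: bromonium formation at the 12E-alkene and 7-exo attack of the C7 hydroxyl at C12 anti to bromine closes the oxepane, the E geometry fixing the C12–O/C13–Br relationship, and closure over the C8 edge of the oxolane with the C13–C15 end turned away from the ring system should give 12R,13S.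

Step 19
Reactants: 27 tert-butyl{2-[(1S,3R,5S,6S,8S)-5-bromo-3-[(1S)-1-bromopropyl]-2,7-dioxabicyclo[4.2.1]nonan-8-yl]ethoxy}diphenylsilane
Product: 28 2-[(1S,3R,5S,6S,8S)-5-bromo-3-[(1S)-1-bromopropyl]-2,7-dioxabicyclo[4.2.1]nonan-8-yl]ethan-1-ol
Conditions: HF·pyridine, THF/pyridine, 0 °C to rt
Reagents that add atoms: none
Why: Fluoride-mediated desilylation under mildly acidic conditions removes the silyl ether without a base that could eliminate HBr.

Step 20
Reactants: 28 2-[(1S,3R,5S,6S,8S)-5-bromo-3-[(1S)-1-bromopropyl]-2,7-dioxabicyclo[4.2.1]nonan-8-yl]ethan-1-ol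
Product: 29 2-[(1S,3R,5S,6S,8S)-5-bromo-3-[(1S)-1-bromopropyl]-2,7-dioxabicyclo[4.2.1]nonan-8-yl]acetaldehyde
Conditions: Dess–Martin periodinane, NaHCO3, CH2Cl2, 0 °C to rt
Reagents that add atoms: none
Why: Dess–Martin oxidation gives the β-alkoxy aldehyde under neutral conditions that avoid β-elimination of O1.

Step 21
Reactants: 29 2-[(1S,3R,5S,6S,8S)-5-bromo-3-[(1S)-1-bromopropyl]-2,7-dioxabicyclo[4.2.1]nonan-8-yl]acetaldehyde; 30 1,3-bis(triisopropylsilyl)propyne
Product: 33 {(3Z)-5-[(1S,3R,5S,6S,8S)-5-bromo-3-[(1S)-1-bromopropyl]-2,7-dioxabicyclo[4.2.1]nonan-8-yl]pent-3-en-1-yn-1-yl}tri(propan-2-yl)silane, via lithiated propyne 31 (not isolated), via lithium alkoxide adduct 32 (not isolated)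
Conditions: 30, n-BuLi, THF, −78 °C; then 29, −78 °C to rt
Reagents that add atoms: none
Why: Yamamoto–Peterson olefination: the lithiated bis-silyl propyne adds to the aldehyde and the β-silyl alkoxide loses silanolate by syn elimination, the bulky triisopropylsilyl groups favouring the Z-enyne.

Step 22
Reactants: 33 {(3Z)-5-[(1S,3R,5S,6S,8S)-5-bromo-3-[(1S)-1-bromopropyl]-2,7-dioxabicyclo[4.2.1]nonan-8-yl]pent-3-en-1-yn-1-yl}tri(propan-2-yl)silane
Product: 34 (1S,3R,5S,6S,8S)-5-bromo-3-[(1S)-1-bromopropyl]-8-[(2Z)-pent-2-en-4-yn-1-yl]-2,7-dioxabicyclo[4.2.1]nonane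
Conditions: Bu4NF, THF, 0 °C
Reagents that add atoms: none
Why: Fluoride-induced protodesilylation of the alkynylsilane; brief exposure at 0 °C should leave the secondary bromides untouched.

**Compound list**

1 | L-malic acid, (2S)-2-hydroxybutanedioic acid | O[C@@H](CC(O)=O)C(O)=O | starting material
2 | 2-[(4S)-2,2-dimethyl-5-oxo-1,3-dioxolan-4-yl]acetic acid | CC1(C)O[C@@H](CC(O)=O)C(=O)O1 | intermediate
3 | (5S)-5-(2-hydroxyethyl)-2,2-dimethyl-1,3-dioxolan-4-one | CC1(C)O[C@@H](CCO)C(=O)O1 | intermediate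
4 | (5S)-5-[2-(tert-butyldiphenylsilyloxy)ethyl]-2,2-dimethyl-1,3-dioxolan-4-one | CC1(C)O[C@@H](CCO[Si](c2ccccc2)(c2ccccc2)C(C)(C)C)C(=O)O1 | intermediate
5 | (2S)-4-(tert-butyldiphenylsilyloxy)-2-hydroxy-N-methoxy-N-methylbutanamide | CON(C)C(=O)[C@@H](O)CCO[Si](c1ccccc1)(c1ccccc1)C(C)(C)C | intermediate
6 | (3S)-5-(tert-butyldiphenylsilyloxy)-3-hydroxypentan-2-one | CC(=O)[C@@H](O)CCO[Si](c1ccccc1)(c1ccccc1)C(C)(C)C | intermediate
7 | vinylmagnesium bromide | C=C[Mg]Br | starting material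
8 | (4S)-6-(tert-butyldiphenylsilyloxy)-3-methylhex-1-ene-3,4-diol (both C3 epimers) | C=CC(C)(O)[C@@H](O)CCO[Si](c1ccccc1)(c1ccccc1)C(C)(C)C | intermediate
9 | (4S)-4-benzyl-1,3-oxazolidin-2-one | O=C1N[C@@H](Cc2ccccc2)CO1 | starting material
10 | benzyloxyacetyl chloride | O=C(Cl)COCc1ccccc1 | starting material
11 | N-lithio (4S)-4-benzyl-1,3-oxazolidin-2-one | [Li]N1[C@@H](Cc2ccccc2)COC1=O | intermediate
12 | (4S)-4-benzyl-3-[2-(benzyloxy)acetyl]-1,3-oxazolidin-2-one | O=C(COCc1ccccc1)N1[C@@H](Cc2ccccc2)COC1=O | intermediate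
13 | (E)-1-bromopent-2-ene | CC/C=C/CBr | starting material
14 | (E)-1-iodopent-2-ene | CC/C=C/CI | intermediate
15 | sodium (Z)-enolate of 12 | [Na]O/C(=C\OCc1ccccc1)N1[C@@H](Cc2ccccc2)COC1=O | intermediate
16 | (4S)-4-benzyl-3-[(2R,4E)-2-(benzyloxy)hept-4-enoyl]-1,3-oxazolidin-2-one | CC/C=C/C[C@@H](OCc1ccccc1)C(=O)N1[C@@H](Cc2ccccc2)COC1=O | intermediate
17 | (2R,4E)-2-(benzyloxy)hept-4-en-1-ol | CC/C=C/C[C@@H](OCc1ccccc1)CO | intermediate
18 | (2R,4E)-2-(benzyloxy)hept-4-enal | CC/C=C/C[C@@H](OCc1ccccc1)C=O | intermediate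
19 | (5S)-2-[(1R,3E)-1-(benzyloxy)hex-3-en-1-yl]-5-[2-(tert-butyldiphenylsilyloxy)ethyl]-4-ethenyl-4-methyl-1,3-dioxolane (mixture at C2 and C4) | CC/C=C/C[C@@H](OCc1ccccc1)C1OC(C)(C=C)[C@H](CCO[Si](c2ccccc2)(c2ccccc2)C(C)(C)C)O1 | intermediate
20 | O1=C9 oxocarbenium chloride carrying the trichlorostannyl ether of the tertiary carbinol | CC/C=C/C[C@@H](OCc1ccccc1)C=[O+][C@@H](CCO[Si](c2ccccc2)(c2ccccc2)C(C)(C)C)C(C)(C=C)O[Sn](Cl)(Cl)Cl.[Cl-] | intermediate
21 | 2,6-cis-oxan-4-yl cation (C7 cation) chloride carrying the trichlorostannyl ether on the adjacent carbinol carbon | CC/C=C/C[C@@H](OCc1ccccc1)[C@@H]1C[CH+]C(C)(O[Sn](Cl)(Cl)Cl)[C@H](CCO[Si](c2ccccc2)(c2ccccc2)C(C)(C)C)O1.[Cl-] | intermediate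
22 | 1-[(2S,3S,5S)-5-[(1R,3E)-1-(benzyloxy)hex-3-en-1-yl]-2-[2-(tert-butyldiphenylsilyloxy)ethyl]oxolan-3-yl]ethan-1-one | CC(C)(C)[Si](c1ccccc1)(c1ccccc1)OCC[C@@H]1O[C@H]([C@H](OCc2ccccc2)C/C=C/CC)C[C@@H]1C(C)=O | intermediate
23 | (2S,3S,5S)-5-[(1R,3E)-1-(benzyloxy)hex-3-en-1-yl]-2-[2-(tert-butyldiphenylsilyloxy)ethyl]oxolan-3-yl acetate | CC(C)(C)[Si](c1ccccc1)(c1ccccc1)OCC[C@@H]1O[C@H]([C@H](OCc2ccccc2)C/C=C/CC)C[C@@H]1OC(C)=O | intermediate
24 | (2S,3S,5S)-2-[2-(tert-butyldiphenylsilyloxy)ethyl]-5-[(1R,3E)-1-hydroxyhex-3-en-1-yl]oxolan-3-yl acetate | CC(C)(C)[Si](c1ccccc1)(c1ccccc1)OCC[C@@H]1O[C@H]([C@H](O)C/C=C/CC)C[C@@H]1OC(C)=O | intermediate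
25 | (2S,3S,5S)-5-[(1S,3E)-1-bromohex-3-en-1-yl]-2-[2-(tert-butyldiphenylsilyloxy)ethyl]oxolan-3-yl acetate | CC(C)(C)[Si](c1ccccc1)(c1ccccc1)OCC[C@@H]1O[C@H]([C@@H](Br)C/C=C/CC)C[C@@H]1OC(C)=O | intermediate
26 | (2S,3S,5S)-5-[(1S,3E)-1-bromohex-3-en-1-yl]-2-[2-(tert-butyldiphenylsilyloxy)ethyl]oxolan-3-ol | CC(C)(C)[Si](c1ccccc1)(c1ccccc1)OCC[C@@H]1O[C@H]([C@@H](Br)C/C=C/CC)C[C@@H]1O | intermediate
27 | tert-butyl{2-[(1S,3R,5S,6S,8S)-5-bromo-3-[(1S)-1-bromopropyl]-2,7-dioxabicyclo[4.2.1]nonan-8-yl]ethoxy}diphenylsilane | CC(C)(C)[Si](c1ccccc1)(c1ccccc1)OCC[C@@H]1O[C@H]2C[C@@H]1O[C@@H]([C@@H](Br)CC)C[C@@H]2Br | intermediate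
28 | 2-[(1S,3R,5S,6S,8S)-5-bromo-3-[(1S)-1-bromopropyl]-2,7-dioxabicyclo[4.2.1]nonan-8-yl]ethan-1-ol | OCC[C@@H]1O[C@H]2C[C@@H]1O[C@@H]([C@@H](Br)CC)C[C@@H]2Br | intermediate
29 | 2-[(1S,3R,5S,6S,8S)-5-bromo-3-[(1S)-1-bromopropyl]-2,7-dioxabicyclo[4.2.1]nonan-8-yl]acetaldehyde | O=CC[C@@H]1O[C@H]2C[C@@H]1O[C@@H]([C@@H](Br)CC)C[C@@H]2Br | intermediate
30 | 1,3-bis(triisopropylsilyl)propyne | CC(C)[Si](C(C)C)(C(C)C)CC#C[Si](C(C)C)(C(C)C)C(C)C | starting material
31 | 1,3-bis(triisopropylsilyl)prop-2-yn-1-yllithium | [Li]C(C#C[Si](C(C)C)(C(C)C)C(C)C)[Si](C(C)C)(C(C)C)C(C)C | intermediate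
32 | lithium alkoxide of the β-silyl carbinol adduct of 31 and 29 (two new centres, uncontrolled) | CC(C)[Si](C(C)C)(C(C)C)C#CC([Si](C(C)C)(C(C)C)C(C)C)C(O[Li])C[C@@H]1O[C@H]2C[C@@H]1O[C@@H]([C@@H](Br)CC)C[C@@H]2Br | intermediate
33 | {(3Z)-5-[(1S,3R,5S,6S,8S)-5-bromo-3-[(1S)-1-bromopropyl]-2,7-dioxabicyclo[4.2.1]nonan-8-yl]pent-3-en-1-yn-1-yl}tri(propan-2-yl)silane | CC(C)[Si](C(C)C)(C(C)C)C#C/C=C\C[C@@H]1O[C@H]2C[C@@H]1O[C@@H]([C@@H](Br)CC)C[C@@H]2Br | intermediate
34 | (1S,3R,5S,6S,8S)-5-bromo-3-[(1S)-1-bromopropyl]-8-[(2Z)-pent-2-en-4-yn-1-yl]-2,7-dioxabicyclo[4.2.1]nonane (6S,7S,9S,10S,12R,13S in chain numbering) | C#C/C=C\C[C@@H]1O[C@H]2C[C@@H]1O[C@@H]([C@@H](Br)CC)C[C@@H]2Br | target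

**Step count and risks**

Total step count: 22. Longest linear sequence: 17 steps (steps 1–6, then 12–22, from L-malic acid).

Steps most likely to fail:

1. Step 18 (oxepane closure). The 7-exo attack may lose to participation of the ring oxygen O1 (5-exo opening of the bromonium ion to a bicyclic oxonium ion) or to 8-endo attack at C13. The two alkene faces may also be poorly differentiated, which would erode the C12/C13 configuration. The fallback sets the C12 configuration by reagent control and sets out from 26. Asymmetric epoxidation of the E-alkene with the L-fructose-derived (enantiomeric Shi) ketone and KHSO5 (Oxone), K2CO3, MeCN/dimethoxymethane/buffer at 0 °C should give the (12S,13S)-epoxide, epoxy bromo alcohol F1. Camphorsulfonic acid in CH2Cl2 would open the epoxide by 7-exo attack of the C7 hydroxyl at C12 with inversion to give the oxepane carbinol F2. Its C13 hydroxyl needs one extra inversion, so a Mitsunobu reaction (4-nitrobenzoic acid, PPh3, diisopropyl azodicarboxylate) would give the 4-nitrobenzoate F3, and methanolysis (K2CO3, MeOH, 0 °C) the epimeric carbinol F4. Bromination with inversion (CBr4, P(n-C8H17)3, toluene, 70 °C) comes back to the route at 27.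

2. Step 14 (Baeyer–Villiger oxidation beside an alkene). The Lewis acid may epimerise C7 before oxygen insertion, or the hindered methyl ketone may react so slowly that forcing conditions begin to oxidise the alkene. The fallback masks the alkene and uses a peracid, setting out from 22. Pyridinium tribromide in CH2Cl2 at −78 °C would add bromine anti to the E-alkene to give the dibromo ketone F5. CF3CO3H buffered with Na2HPO4 in CH2Cl2 would then carry out the Baeyer–Villiger oxidation to the dibromo acetate F6. Zinc dust in AcOH/Et2O at 0 °C would regenerate the E-alkene by reductive anti elimination, coming back to the route at 23.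

3. Step 16 (bromide at C10). E2 elimination toward the diene, or participation of O1 leading to retention or ring expansion, may compete with the SN2 displacement of the phosphonium intermediate. The fallback separates activation from displacement and sets out from 24. Chloromethanesulfonyl chloride and 2,6-lutidine in CH2Cl2 at 0 °C would give the chloromethanesulfonate F7, which Bu4NBr in toluene at 40–60 °C would displace with inversion, coming back to the route at 25.

**Further compounds**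

F1 | step 18 | (2S,3S,5S)-5-{(1S)-1-bromo-2-[(2S,3S)-3-ethyloxiran-2-yl]ethyl}-2-[2-(tert-butyldiphenylsilyloxy)ethyl]oxolan-3-ol | CC(C)(C)[Si](c1ccccc1)(c1ccccc1)OCC[C@@H]1O[C@H]([C@@H](Br)C[C@@H]2O[C@H]2CC)C[C@@H]1O
F2 | step 18 | (1S)-1-[(1S,3R,5S,6S,8S)-5-bromo-8-[2-(tert-butyldiphenylsilyloxy)ethyl]-2,7-dioxabicyclo[4.2.1]nonan-3-yl]propan-1-ol | CC(C)(C)[Si](c1ccccc1)(c1ccccc1)OCC[C@@H]1O[C@H]2C[C@@H]1O[C@@H]([C@@H](O)CC)C[C@@H]2Br
F3 | step 18 | (1R)-1-[(1S,3R,5S,6S,8S)-5-bromo-8-[2-(tert-butyldiphenylsilyloxy)ethyl]-2,7-dioxabicyclo[4.2.1]nonan-3-yl]propyl 4-nitrobenzoate | CC(C)(C)[Si](c1ccccc1)(c1ccccc1)OCC[C@@H]1O[C@H]2C[C@@H]1O[C@@H]([C@H](OC(=O)c3ccc(cc3)[N+](=O)[O-])CC)C[C@@H]2Br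
F4 | step 18 | (1R)-1-[(1S,3R,5S,6S,8S)-5-bromo-8-[2-(tert-butyldiphenylsilyloxy)ethyl]-2,7-dioxabicyclo[4.2.1]nonan-3-yl]propan-1-ol | CC(C)(C)[Si](c1ccccc1)(c1ccccc1)OCC[C@@H]1O[C@H]2C[C@@H]1O[C@@H]([C@H](O)CC)C[C@@H]2Br
F5 | step 14 | 1-[(2S,3S,5S)-5-[(1R)-1-(benzyloxy)-3,4-dibromohexyl]-2-[2-(tert-butyldiphenylsilyloxy)ethyl]oxolan-3-yl]ethan-1-one (anti dibromide, both 3,4-erythro forms) | CC(C)(C)[Si](c1ccccc1)(c1ccccc1)OCC[C@@H]1O[C@H]([C@H](OCc2ccccc2)CC(Br)C(Br)CC)C[C@@H]1C(C)=O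
F6 | step 14 | (2S,3S,5S)-5-[(1R)-1-(benzyloxy)-3,4-dibromohexyl]-2-[2-(tert-butyldiphenylsilyloxy)ethyl]oxolan-3-yl acetate (anti dibromide, both 3,4-erythro forms) | CC(C)(C)[Si](c1ccccc1)(c1ccccc1)OCC[C@@H]1O[C@H]([C@H](OCc2ccccc2)CC(Br)C(Br)CC)C[C@@H]1OC(C)=O
F7 | step 16 | (2S,3S,5S)-2-[2-(tert-butyldiphenylsilyloxy)ethyl]-5-[(1R,3E)-1-{[(chloromethyl)sulfonyl]oxy}hex-3-en-1-yl]oxolan-3-yl acetate | CC(C)(C)[Si](c1ccccc1)(c1ccccc1)OCC[C@@H]1O[C@H]([C@H](OS(=O)(=O)CCl)C/C=C/CC)C[C@@H]1OC(C)=O
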